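(The earlier runs and the new flask were generated by integration with made-up constants; noise was put on by code.)

Answer 3 questions about the north-west flask, which is followed on to 1.5 h.

- left-handed product and right-handed product together, in percent of the left-handed substrate and right-handed substrate charged together, at 1.5 h
- excess of left-handed product over right-handed product in the product at 1.5 h
- whether the exchange between left-handed substrate and right-handed substrate keeps pace with the reaction: how far the product's excess at 1.5 h gets from its value without exchange to its value with instant exchange (above 80 % keeps pace, below 20 % hardly takes part, else lags behind)

the same everywhere: left-handed substrate 0.23 M; right-handed substrate 0.23 M; free catalyst 2.2 mM; racemization catalyst 0.23 mM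
- north-west: reagent 0.46 M; impurity 57 µM; the very flask that is asked about, followed so far
- south-west: reagent 0.46 M; impurity 110 µM; run made earlier
- flask: reagent 0.460 M; impurity 57 µM; time 1.5 h

| run | time / min | left-handed product / % | right-handed product / % | left-handed substrate / % |
|---|---|---|---|---|
| north-west | 12.0 | 59 | 3 | 19 |
| north-west | 25.0 | 59 | 6 | 17 |
| north-west | 30.0 | 61 | 7 | 17 |
| north-west | 50.0 | 65 | 8 | 14 |
| south-west | 5.00 | 41 | 6 | 24 |
| south-west | 12.0 | 52 | 4 | 18 |
| south-west | 25.0 | 64 | 9 | 14 |
| south-west | 60.0 | 58 | 7 | 18 |

(each reading ± 2 percentage points)

- free catalyst is single-handed; left-handed substrate and right-handed substrate are mirror images of each other, charged as a racemate, each of them at the stated concentration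
- an excess is the difference of the two amounts in percent of their sum
- an excess is below zero if the other one leads

Run the flask slowly, beginning with the first minutes. The south-west run, which differs from the north-west run in its impurity charge, already holds 47.0 % of product at 5.00 min.

Now take the middle. At 12.0 min the north-west run holds 59 % of left-handed product, more than the half of the charge that began left-handed, so right-handed substrate has crossed over. Left-handed substrate, at 19 %, stands level with the right-handed substrate found by difference, 19.0 %. Reckon, then, that the exchange keeps pace.

Then read the end. From 25.0 min on, the readings of the product total rise in the north-west run but fall in the south-west run, and the two average 68.7 % and 69.0 %. The doubled impurity therefore shows no effect beyond the scatter. Pool these readings: left-handed product averages 61.4 % and right-handed product 7.40 %, which reads as a stall level of 68.8 %, with the scatter of those readings on it.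

Now watch the reagent, whose charge equals both substrates together. Carry one number, 68.8 %: the reagent yield, product made per reagent charged. Commit to the stall holding until 1.5 h, which gives a total of 68.8 % and an excess of 78.5 %.

The forecast says 77 %, 79 % and keeps pace, holding that “the catalyst is probably dying”. The flask gives 68.3 %, 81.5 % and keeps pace, at 93 % of the way.

    reagent + free catalyst + left-handed substrate → free catalyst + left-handed product (k = 480 /M²/min)
    reagent + free catalyst + right-handed substrate → free catalyst + right-handed product (k = 44.0 /M²/min)
    left-handed substrate + racemization catalyst ⇌ right-handed substrate + racemization catalyst, rate k3*[racemization catalyst]*[left-handed substrate] forward; the back reaction follows from the equilibrium constant (k = 4300 /M/min)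
    racemization catalyst + impurity → spent catalyst A (k = 1.60 × 10⁵ /M/min)
    reagent + free catalyst → spent catalyst B (k = 0.0380 /M/min)
    2 reagent → self-condensation product (k = 0.200 /M/min)

Reagent is the limiting reagent in this flask: at 1.50 h, 0.015 % of its charge is left, against 32 % of the left-handed substrate's own charge. At 1.50 h the half-life of left-handed substrate by the making of left-handed product stands at 170 h, far longer than the 1.5 h allowed. The reagent yield of this flask is 68.3 %, while self-condensation product holds 31.6 % of the reagent charged. In the neighbour charged with 0.12 M of reagent, the total of 23.8 % makes the reagent yield 91.1 %.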